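## Structural features

The target is a cembranolide: a 14-membered carbocycle (C1–C14) fused cis across C1–C2 to an α-methylene-γ-butyrolactone (C15 carries the exocyclic methylene C17, C16 is the carbonyl, the ring oxygen sits on C2). Going round the large ring from C2 there are an E trisubstituted alkene C3=C4 (methyl on C4), one methylene C5, an E disubstituted alkene C6=C7, the tertiary carbinol C8 (S), the C9–C10 link, a cis trisubstituted epoxide C11–C12 (methyl on C12, C10 and C13 on the same side) and the acetoxy carbon C13 (R), which returns to C1 through C14. The six stereocentres form two clusters, C1/C2 (both S) and C11/C12/C13, plus the isolated C8, which is four atoms from either cluster, so no cluster can be relied on to control another. Fragile groups are the methylene lactone (a Michael acceptor), the skipped diene with its doubly allylic C5, the tertiary allylic alcohol (which ionises in acid and, once free, can open the epoxide at C11 in a 5-exo mode) and the epoxide next to an acetate. The real difficulty is to set the C11–C13 triad in the right absolute sense in a flexible ring remote from C1/C2 and C8, and to carry the methylene lactone through the sequence. The key step uses the fact that C2 is at once the lactone carbinol, allylic to the methyl-bearing C3=C4 alkene, and the neighbour of C1, which bears the acrylate carbons C15–C17. A terminal alkyne C3≡C4 can therefore be turned into the E alkenyl nucleophile with the C4 methyl in place and added to a C2 aldehyde under control by C1, after which the C2 alkoxide closes the five-membered ring on C16.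

## Logic of the disconnections

**28 ⇒ 27 (O–Si at C8).** The C8 oxygen stays silylated to the end, because a free C8 hydroxyl would direct epoxidation to C6=C7 and could open the epoxide at C11. The forward step must be a near-neutral fluoride cleavage.

**27 ⇒ 26 (C13–O, with inversion).** Hydroxyl-directed epoxidation puts the epoxide oxygen on the side of the carbinol oxygen, whereas the target has the C13 oxygen on the other side. The acetate is therefore introduced by invertive substitution. The demand is a clean SN2 reaction at a carbinol flanked by a fully substituted epoxide carbon.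

**26 ⇒ 25 (C11–O and C12–O).** Removing the epoxide leaves an allylic alcohol whose hydroxyl selects C11=C12 among four alkenes and fixes two stereocentres from one. The forward step needs oxygen delivery syn to the hydroxyl in the conformer imposed by the Z alkene, and a capped C8 oxygen.

**25 ⇒ 24 (C12–C13).** Cutting between the alkenyl carbon and the carbinol opens the ring to a chain with a Z alkenyl iodide and an aldehyde, two groups that tolerate everything else in the molecule. The forward step needs high dilution, retention of the Z geometry, and the 13S carbinol.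

**24 ⇒ 23 ⇒ 22 (oxidation level and protection at C13).** No skeletal bond changes. The aldehyde is unveiled only just before ring closure, from an ether orthogonal to the tertiary silyl ether.

**22 ⇒ 7 + 17 + 18 (C2–C3, C4–CH3, O–C16).** This is the convergent cut: one flask joins two halves of similar size, builds the trisubstituted alkene, the C2 stereocentre and the lactone. It demands regio- and syn-selective methylmetalation, Felkin–Anh addition controlled by C1, and a C1 centre in 17 that survives.

**7 ⇒ 6 (C4–C5).** The sp–sp3 bond is cut to a primary allylic chloride and an ethynyl nucleophile. The terminal alkyne enters last, so it never meets the ylide base or the metathesis catalyst. The forward step needs SN2 rather than SN2' attack.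

**6 ⇒ 5 (C11=C12).** The iodoalkene goes back to an aldehyde and an α-iodo ylide, which demands Z selectivity.

**5 ⇒ 4 (C6=C7).** Cross-metathesis extends the vinyl group on C8 by a chloromethyl carbon. It is placed after the trisubstituted alkene of 2 has been cleaved (otherwise ring closure to a cyclopentene would win) and before the iodoalkene exists.

**4 ⇒ 2 ⇒ 1 (C11=C(CH3)2, then O–Si).** The aldehyde comes from the trisubstituted alkene of 2. C8 is taken from the chiral pool in 1, so no reaction has to create the isolated stereocentre.

**17 ⇒ 15 ⇒ 13 + 14 (C2 oxidation level, then C1–C2).** The formyl group is traced to a nitromethyl group, and C1–C2 to an allylic substitution in which 14 serves as a formyl anion equivalent. The forward steps need catalyst control at C1 and an aldehyde release that spares the acidic C1–H.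

**13 ⇒ 12 ⇒ 10 + 11 (carbonate C–O, then C1–C15).** The acrylate unit and C1 are joined by a Morita–Baylis–Hillman reaction. Its carbinol configuration is irrelevant because it is erased later.

**10 ⇒ 9 ⇒ 8.** Oxidation and mono-protection of a symmetric diol.

## Other disconnections considered

**Alternative 1:** The cut is C4–C5, with C3=C4 traced back to an alkyne and C6=C7 to a terminal allyl group. In the forward sense [CpRu(MeCN)3]PF6 would couple the prop-1-ynyl group on C2 with the allyl group on C8 of the open-chain lactone A1 (ruthenacyclopentene, β-hydride loss from C7, reductive elimination) and give A2, which has the constitution and configuration of 27.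
- *In favour:* ring, C4–C5 bond and both skipped alkenes arise in one catalytic, atom-economical event, and both E geometries follow from the mechanism. Because ring closure is the last C–C bond formation, C11–C13 can be built in open chain under reagent control. On this point it is better than the chosen plan, which sets C13 during macrocyclisation and epoxidises the ring. It also needs no stoichiometric chromium.
- *Against:* the internal alkyne raises a regiochemical question (bond to C4, not C3) that the terminal alkyne of 7 does not. The allyl group sits on the fully substituted C8. Cationic ruthenium would meet the epoxide, the acetate, an ionisable propargylic acyloxy group at C2 and the methylene lactone, itself an alkene with an allylic hydrogen at C1.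
- *Comparison:* the cis-lactone of A1 still requires a carbon nucleophile to add to a C2 aldehyde next to C1, so the facial-selectivity problem is moved, not removed. The entropic demand of the 14-ring closure is equal. Step count should be comparable or slightly higher, since A1 must carry all six stereocentres.

**Alternative 2:** The cut is C15–C16 and C16–O: the carbonyl leaves as CO, giving the macrocyclic homopropargylic alcohol A3. Forward, PdCl2(PPh3)2/SnCl2 under CO would convert the C2 hydroxyl and the C1 ethynyl group of A3 into the methylene lactone A4.
- *In favour:* the Michael acceptor appears late and no labile acrylate aldehyde such as 17 is needed; on both points it is better than the chosen plan. The C1/C2 pair of A3 is the product type of allenylmetal additions to an enal, which is at least equal to Felkin control.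
- *Against:* the step forms one C–C and one C–O bond on a ring that must already exist, whereas the chosen step forms two C–C bonds and the C–O bond while joining the fragments. The acidic, tin-containing medium meets an allylic C2 hydroxyl, a tertiary allylic silyl ether and an allylic 4-methoxybenzyl ether, so ionisation or π-allyl formation are plausible.
- *Comparison:* the end game after A4 (ether cleavage at C13, epoxidation, inversion, desilylation) is the same as after 25, so the two are equal there. Oxidative removal of an allylic 4-methoxybenzyl ether may, however, over-oxidise to the enone. The route is probably a few steps longer.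

**Alternative 3:** The cut is C10–C11. Forward, 9-BBN would add to the C9=C10 vinyl group on C8 of the open-chain compound A5, and Pd(dppf)Cl2 with aqueous Cs2CO3 would couple the C10 borane with the Z alkenyl iodide at C11 to give the macrocycle A6.
- *In favour:* the sp3–sp2 coupling is stereospecific and a well-tried ring closure. C13 is already in place as its ether, so no stereocentre is created in the cyclisation; this is better than the chosen plan. It is catalytic in zerovalent palladium instead of needing excess divalent chromium.
- *Against:* 9-BBN would not spare a methylene lactone, which is why A6 has a saturated lactone; C17 must then be added by enolate chemistry on the macrocycle. C8 of A5 bears a vinyl and an alkenyl group, a doubly allylic tertiary ether that cannot be taken from 1 and ionises easily. One of four alkenes must be hydroborated selectively at a neopentyl-like position, and aqueous base meets the lactone.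
- *Comparison:* the end game after ring closure is equal. Step economy is worse, because of the separate methylenation and the de novo construction of C8.

Key step: step 12

**Remarks and assumptions**
- Cembrane numbering is used throughout: ring C1–C14; C15 is the lactone α-carbon, C16 the carbonyl, C17 the exocyclic methylene.
- Compounds 7, 17 and 22 were checked atom by atom against the target (C8 S in 7; C1 S in 17; C1 S, C2 S and C3/C14 cis in 22); they agree and stand as drawn.
- Design points beyond the bare disconnection:
  - the trisubstituted alkene of 2 is cleaved before metathesis and the iodoalkene is made after it;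
  - the terminal alkyne enters last;
  - 17 is released without acid and used at once;
  - the alane is activated with MeLi, not n-BuLi, to spare the alkenyl iodide;
  - the C8 silyl ether is kept to the last step.
- Assumption: (DHQD)2PHAL is taken to give the S configuration at C1 in step 10; if the sense of induction is the opposite, the pseudo-enantiomeric (DHQ)2PHAL is used.
- Assumption: by the usual vanadium transition-state model, allylic 1,3-strain (C10 cis to C13) is taken to outweigh the 1,2-interaction with the C12 methyl in step 16.

## Route

Step 1
Reactants: 1 (S)-linalool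
Product: 2 (3S)-3,7-dimethyl-3-(triethylsilyloxy)octa-1,6-diene
Conditions: TESOTf (1.2 equiv), 2,6-lutidine (1.5 equiv), CH2Cl2, −78 → 0 °C
Reagents that add atoms: triethylsilyl trifluoromethanesulfonate, CC[Si](CC)(CC)OS(=O)(=O)C(F)(F)F
Why: Silylation of a tertiary alcohol; the silyl triflate with a hindered pyridine base reacts where the chloride would not, and the C8 stereocentre is not touched.

Step 2
Reactants: 2 (3S)-3,7-dimethyl-3-(triethylsilyloxy)octa-1,6-diene
Product: 4 (4S)-4-methyl-4-(triethylsilyloxy)hex-5-enal, via trisubstituted epoxide 3 (not isolated)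
Conditions: mCPBA (1.05 equiv), CH2Cl2, 0 °C; then H5IO6 (1.2 equiv), THF–H2O, 0 °C
Reagents that add atoms: 3-chloroperoxybenzoic acid, OOC(=O)c1cccc(Cl)c1
Why: Peracid epoxidation selects the electron-rich trisubstituted alkene over the vinyl group, which is deactivated by the allylic silyloxy group; periodic acid then hydrates and cleaves the epoxide (glycol cleavage). This removes the alkene that would otherwise close a cyclopentene by ring-closing metathesis in step 3.

Step 3
Reactants: 4 (4S)-4-methyl-4-(triethylsilyloxy)hex-5-enal
Product: 5 (4S,5E)-7-chloro-4-methyl-4-(triethylsilyloxy)hept-5-enal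
Conditions: (Z)-1,4-dichlorobut-2-ene (3 equiv), second-generation Hoveyda–Grubbs catalyst (5 mol %), CH2Cl2, 40 °C
Reagents that add atoms: (Z)-1,4-dichlorobut-2-ene, ClC/C=C\CCl
Why: Olefin cross-metathesis between a hindered vinyl group on a fully substituted carbon, which does not homodimerise, and an excess of a reactive 1,2-disubstituted partner; the bulky allylic centre should enforce the E alkene and the aldehyde is tolerated. No second alkene is present in 4, so no ring closure can compete.

Step 4
Reactants: 5 (4S,5E)-7-chloro-4-methyl-4-(triethylsilyloxy)hept-5-enal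
Product: 6 (2E,4S,7Z)-1-chloro-8-iodo-4-methyl-4-(triethylsilyloxy)nona-2,7-diene
Conditions: EtPPh3I, n-BuLi, THF, 23 °C; I2, −78 °C; NaN(SiMe3)2, −20 °C; then 5, −78 → −20 °C
Reagents that add atoms: ethyltriphenylphosphonium iodide, CC[P+](c1ccccc1)(c1ccccc1)c1ccccc1.[I-]; iodine, II
Why: Stork–Zhao olefination: the α-iodo ylide made in the flask reacts with the aldehyde under kinetic control through the cis-oxaphosphetane and should give the Z 2-iodoalk-2-ene. At low temperature the Wittig reaction should outpace alkylation of the ylide by the allylic chloride.

Step 5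
Reactants: 6 (2E,4S,7Z)-1-chloro-8-iodo-4-methyl-4-(triethylsilyloxy)nona-2,7-diene
Product: 7 (4E,6S,9Z)-10-iodo-6-methyl-6-(triethylsilyloxy)undeca-4,9-dien-1-yne (fragment 1)
Conditions: HC≡CMgBr (3 equiv), CuBr·SMe2 (0.2 equiv), THF, 0 → 45 °C
Reagents that add atoms: ethynylmagnesium bromide, C#C[Mg]Br
Why: Copper-catalysed SN2 coupling of a primary allylic chloride with an alkynyl Grignard reagent gives the skipped enyne. Attack at the γ-carbon is blocked by the adjacent quaternary C8, and without palladium the alkenyl iodide should not couple.

Step 6
Reactants: 8 propane-1,3-diol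
Product: 9 3-[(4-methoxybenzyl)oxy]propan-1-ol
Conditions: NaH (1.0 equiv), 4-methoxybenzyl chloride (1.0 equiv), diol (3 equiv), THF–DMF, 0 → 23 °C
Reagents that add atoms: 4-methoxybenzyl chloride, COc1ccc(CCl)cc1
Why: Williamson ether synthesis; the excess of diol makes the mono-ether the main product.

Step 7
Reactants: 9 3-[(4-methoxybenzyl)oxy]propan-1-ol
Product: 10 3-[(4-methoxybenzyl)oxy]propanal
Conditions: TEMPO (0.1 equiv), PhI(OAc)2 (1.1 equiv), CH2Cl2, 23 °C
Reagents that add atoms: none
Why: Oxoammonium (TEMPO) oxidation stops at the aldehyde and is base-free, which avoids β-elimination of the 4-methoxybenzyloxy group.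

Step 8
Reactants: 10 3-[(4-methoxybenzyl)oxy]propanal; 11 methyl acrylate
Product: 12 methyl 3-hydroxy-5-[(4-methoxybenzyl)oxy]-2-methylidenepentanoate (racemic)
Conditions: DABCO (0.5 equiv), methyl acrylate (3 equiv), MeOH, 23 °C, 3–5 d
Reagents that add atoms: none
Why: Morita–Baylis–Hillman reaction: the amine adds to the acrylate, the ammonium enolate adds to the aldehyde and elimination returns the amine. The racemic carbinol centre is erased in step 10, so no control is needed.

Step 9
Reactants: 12 methyl 3-hydroxy-5-[(4-methoxybenzyl)oxy]-2-methylidenepentanoate (racemic)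
Product: 13 methyl 3-[(tert-butoxycarbonyl)oxy]-5-[(4-methoxybenzyl)oxy]-2-methylidenepentanoate (racemic)
Conditions: Boc2O (1.3 equiv), DMAP (0.1 equiv), CH2Cl2, 0 → 23 °C
Reagents that add atoms: di-tert-butyl dicarbonate, CC(C)(C)OC(=O)OC(=O)OC(C)(C)C
Why: DMAP-catalysed acylation turns the hydroxyl into a tert-butyl carbonate, the leaving group that releases its own base (tert-butoxide after loss of CO2) in step 10.

Step 10
Reactants: 13 methyl 3-[(tert-butoxycarbonyl)oxy]-5-[(4-methoxybenzyl)oxy]-2-methylidenepentanoate (racemic); 14 nitromethane
Product: 15 methyl (3S)-5-[(4-methoxybenzyl)oxy]-2-methylidene-3-(nitromethyl)pentanoate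
Conditions: (DHQD)2PHAL (10 mol %), nitromethane (10 equiv), toluene, 23 °C
Reagents that add atoms: none
Why: Lewis-base-catalysed asymmetric allylic alkylation of a Morita–Baylis–Hillman carbonate: the quinuclidine nitrogen adds SN2' with loss of the carbonate, the tert-butoxide formed deprotonates nitromethane, and the nitronate attacks the chiral allylammonium ion SN2', restoring the acrylate and setting C1 (S) under catalyst control. Excess nitromethane suppresses double allylation.

Step 11
Reactants: 15 methyl (3S)-5-[(4-methoxybenzyl)oxy]-2-methylidene-3-(nitromethyl)pentanoate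
Product: 17 methyl (3S)-3-formyl-5-[(4-methoxybenzyl)oxy]-2-methylidenepentanoate (fragment 2), via potassium nitronate 16 (not isolated)
Conditions: KOtBu (1.0 equiv), THF, −78 °C; dimethyldioxirane (1.1 equiv, in acetone), −78 → −20 °C; aq. NaH2PO4/Na2HPO4 (pH 7); used at once
Reagents that add atoms: dimethyldioxirane, CC1(C)OO1
Why: Oxidative Nef reaction: the dioxirane transfers an oxygen atom to the nitronate carbon and nitrite is lost, giving the aldehyde at low temperature without acid. One equivalent of base is consumed by the far more acidic nitromethyl group, so C1–H should not be deprotonated; 17 is not stored.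

Step 12
Reactants: 7 (4E,6S,9Z)-10-iodo-6-methyl-6-(triethylsilyloxy)undeca-4,9-dien-1-yne (fragment 1); 17 methyl (3S)-3-formyl-5-[(4-methoxybenzyl)oxy]-2-methylidenepentanoate (fragment 2); 18 trimethylaluminium
Product: 22 (4S,5S)-5-[(1E,4E,6S,9Z)-10-iodo-2,6-dimethyl-6-(triethylsilyloxy)undeca-1,4,9-trien-1-yl]-4-{2-[(4-methoxybenzyl)oxy]ethyl}-3-methylidenedihydrofuran-2(3H)-one, via alkenyldimethylalane 19 (not isolated), via lithium alkenyltrimethylalanate 20 (not isolated), via aluminate alkoxide 21 (not isolated)
Conditions: 7 (1.2 equiv), AlMe3 (2.4 equiv), Cp2ZrCl2 (0.3 equiv), CH2Cl2, 0 → 23 °C; volatiles removed in vacuo; THF, MeLi (1.2 equiv), −78 °C; 17 (1.0 equiv), −78 → 23 °C; aq. potassium sodium tartrate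
Reagents that add atoms: none
Why: Cp2ZrCl2 and AlMe3 form a cationic methylzirconocene that adds methyl and metal syn across the terminal alkyne, metal on the unhindered C3 and methyl on C4, and exchange to aluminium gives the E alkenylalane 19; the internal alkenes and the alkenyl iodide are not carbometallated. MeLi converts 19 into the more nucleophilic alanate 20, which transfers its sp2 group in preference to methyl to the aldehyde of 17 at −78 °C with retention of alkene geometry, so that C2 and the C4 methyl end up cis (E alkene). The new stereocentre C2 is set by C1 through a Felkin–Anh transition state: the planar C15 substituent stands perpendicular to the carbonyl and anti to the incoming alkenyl group, the C1 hydrogen lies next to the trajectory, and the 2S alkoxide 21 results. On warming, the alkoxide oxygen attacks the ester carbonyl C16 and expels methoxide; this 5-exo-trig acyl substitution closes the γ-lactone, which is cis because the Felkin adduct has C3 and C14 on the same side of the forming ring. The closest known reaction type is zirconium-catalysed methylalumination of terminal alkynes followed by addition of the alkenylalane or its ate complex to an aldehyde, combined with the alkoxide–acrylate lactonisation known from additions of 2-(alkoxycarbonyl)allyl metals. The step needs regio- and syn-selective carbometallation (secured by the terminal alkyne), 1,2-addition to the aldehyde in the presence of ester, acrylate and iodide (alanates are non-basic, add 1,2 and do not exchange with alkenyl iodides), and facial selectivity (secured by the difference between the flat, branched C15 and the unbranched C14 chain).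

Step 13
Reactants: 22 (4S,5S)-5-[(1E,4E,6S,9Z)-10-iodo-2,6-dimethyl-6-(triethylsilyloxy)undeca-1,4,9-trien-1-yl]-4-{2-[(4-methoxybenzyl)oxy]ethyl}-3-methylidenedihydrofuran-2(3H)-one
Product: 23 (4S,5S)-4-(2-hydroxyethyl)-5-[(1E,4E,6S,9Z)-10-iodo-2,6-dimethyl-6-(triethylsilyloxy)undeca-1,4,9-trien-1-yl]-3-methylidenedihydrofuran-2(3H)-one
Conditions: DDQ (1.3 equiv), CH2Cl2–aq. NaH2PO4/Na2HPO4 (pH 7), 0 °C
Reagents that add atoms: none
Why: Oxidative cleavage of the 4-methoxybenzyl ether by hydride abstraction and hydrolysis of the oxocarbenium ion. The tertiary silyl ether, the alkenyl iodide and the isolated alkenes should be inert under buffered conditions at 0 °C.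

Step 14
Reactants: 23 (4S,5S)-4-(2-hydroxyethyl)-5-[(1E,4E,6S,9Z)-10-iodo-2,6-dimethyl-6-(triethylsilyloxy)undeca-1,4,9-trien-1-yl]-3-methylidenedihydrofuran-2(3H)-one
Product: 24 2-{(2S,3S)-2-[(1E,4E,6S,9Z)-10-iodo-2,6-dimethyl-6-(triethylsilyloxy)undeca-1,4,9-trien-1-yl]-4-methylidene-5-oxotetrahydrofuran-3-yl}acetaldehyde, the C13 aldehyde, written with the stereocentres in cembrane terms as 1S,2S,8S
Conditions: Dess–Martin periodinane (1.5 equiv), pyridine, CH2Cl2, 0 → 23 °C
Reagents that add atoms: none
Why: Dess–Martin oxidation of the primary alcohol to the aldehyde under buffered, non-nucleophilic conditions that leave the methylene lactone alone.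

Step 15
Reactants: 24 the C13 aldehyde (1S,2S,8S) with the Z alkenyl iodide at C12
Product: 25 (1S,2S,3E,6E,8S,11Z,13S)-13-hydroxy-8-(triethylsilyloxy)cembra-3,6,11,15(17)-tetraen-16,2-olide
Conditions: CrCl2 (10 equiv), NiCl2 (0.1 equiv), DMSO–THF, 23 °C, slow addition (final 0.002 M)
Reagents that add atoms: none
Why: Nozaki–Hiyama–Kishi reaction: zerovalent nickel inserts into the C–I bond, the alkenyl group passes to trivalent chromium with retention of the Z geometry, and the alkenylchromium adds only to the aldehyde, closing the 14-membered ring at high dilution. C13 is formed under substrate control by the ring-closing transition state; the 13S epimer is the one carried on.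

Step 16
Reactants: 25 (1S,2S,3E,6E,8S,11Z,13S)-13-hydroxy-8-(triethylsilyloxy)cembra-3,6,11,15(17)-tetraen-16,2-olide
Product: 26 (1S,2S,3E,6E,8S,11S,12R,13S)-11,12-epoxy-13-hydroxy-8-(triethylsilyloxy)cembra-3,6,15(17)-trien-16,2-olide
Conditions: VO(acac)2 (5 mol %), tert-butyl hydroperoxide (1.5 equiv, in decane), CH2Cl2, 0 → 23 °C
Reagents that add atoms: tert-butyl hydroperoxide, CC(C)(C)OO
Why: Hydroxyl-directed epoxidation: the allylic alkoxide binds the pentavalent vanadium tert-butylperoxo complex and oxygen is delivered only to C11=C12, on the face of the hydroxyl. Because C10 is cis to C13, allylic 1,3-strain holds C13–H in the alkene plane, so the threo epoxy alcohol should form; its epoxide has the spatial arrangement of the target, and the 12R descriptor differs from the target's 12S only through the priority change on acetylation.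

Step 17
Reactants: 26 (1S,2S,3E,6E,8S,11S,12R,13S)-11,12-epoxy-13-hydroxy-8-(triethylsilyloxy)cembra-3,6,15(17)-trien-16,2-olide
Product: 27 (1S,2S,3E,6E,8S,11S,12S,13R)-13-acetoxy-11,12-epoxy-8-(triethylsilyloxy)cembra-3,6,15(17)-trien-16,2-olide
Conditions: PPh3 (3 equiv), DIAD (3 equiv), AcOH (3 equiv), toluene, 0 → 23 °C
Reagents that add atoms: acetic acid, CC(=O)O
Why: Mitsunobu reaction: the C13 oxygen is activated as an alkoxyphosphonium ion and displaced by acetate in an SN2 process, which inverts C13 to R and installs the acetate in the same step. The fully substituted C12 offers no β-hydrogen, so elimination can only occur toward C14.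

Step 18
Reactants: 27 (1S,2S,3E,6E,8S,11S,12S,13R)-13-acetoxy-11,12-epoxy-8-(triethylsilyloxy)cembra-3,6,15(17)-trien-16,2-olide
Product: 28 (1S,2S,3E,6E,8S,11S,12S,13R)-13-acetoxy-11,12-epoxy-8-hydroxycembra-3,6,15(17)-trien-16,2-olide (CNP0288879.2)
Conditions: TBAF (3 equiv), AcOH (3 equiv), THF, 0 → 23 °C
Reagents that add atoms: none
Why: Fluoride cleaves the Si–O bond; buffering with acetic acid keeps the medium near neutral, so that the acetate should not migrate and the liberated C8 hydroxyl should not open the epoxide at C11.

## Compound list

1 | (S)-linalool | C=C[C@@](C)(O)CCC=C(C)C | starting material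
2 | (3S)-3,7-dimethyl-3-(triethylsilyloxy)octa-1,6-diene | C=C[C@@](C)(O[Si](CC)(CC)CC)CCC=C(C)C | intermediate
3 | (3S)-6,7-epoxy-3,7-dimethyl-3-(triethylsilyloxy)oct-1-ene (both C6 epimers) | C=C[C@@](C)(O[Si](CC)(CC)CC)CCC1OC1(C)C | intermediate (not isolated)
4 | (4S)-4-methyl-4-(triethylsilyloxy)hex-5-enal | C=C[C@@](C)(O[Si](CC)(CC)CC)CCC=O | intermediate
5 | (4S,5E)-7-chloro-4-methyl-4-(triethylsilyloxy)hept-5-enal | ClC/C=C/[C@@](C)(O[Si](CC)(CC)CC)CCC=O | intermediate
6 | (2E,4S,7Z)-1-chloro-8-iodo-4-methyl-4-(triethylsilyloxy)nona-2,7-diene | ClC/C=C/[C@@](C)(O[Si](CC)(CC)CC)CC/C=C(/C)I | intermediate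
7 | (4E,6S,9Z)-10-iodo-6-methyl-6-(triethylsilyloxy)undeca-4,9-dien-1-yne (fragment 1) | C#CC/C=C/[C@@](C)(O[Si](CC)(CC)CC)CC/C=C(/C)I | intermediate
8 | propane-1,3-diol | OCCCO | starting material
9 | 3-[(4-methoxybenzyl)oxy]propan-1-ol | OCCCOCc1ccc(OC)cc1 | intermediate
10 | 3-[(4-methoxybenzyl)oxy]propanal | O=CCCOCc1ccc(OC)cc1 | intermediate
11 | methyl acrylate | C=CC(=O)OC | starting material
12 | methyl 3-hydroxy-5-[(4-methoxybenzyl)oxy]-2-methylidenepentanoate (racemic) | COC(=O)C(=C)C(O)CCOCc1ccc(OC)cc1 | intermediate
13 | methyl 3-[(tert-butoxycarbonyl)oxy]-5-[(4-methoxybenzyl)oxy]-2-methylidenepentanoate (racemic) | COC(=O)C(=C)C(OC(=O)OC(C)(C)C)CCOCc1ccc(OC)cc1 | intermediate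
14 | nitromethane | C[N+](=O)[O-] | starting material
15 | methyl (3S)-5-[(4-methoxybenzyl)oxy]-2-methylidene-3-(nitromethyl)pentanoate | [O-][N+](=O)C[C@@H](CCOCc1ccc(OC)cc1)C(=C)C(=O)OC | intermediate
16 | potassium nitronate of 15 | [K+].[O-][N+]([O-])=C[C@@H](CCOCc1ccc(OC)cc1)C(=C)C(=O)OC | intermediate (not isolated)
17 | methyl (3S)-3-formyl-5-[(4-methoxybenzyl)oxy]-2-methylidenepentanoate (fragment 2) | O=C[C@@H](CCOCc1ccc(OC)cc1)C(=C)C(=O)OC | intermediate
18 | trimethylaluminium | C[Al](C)C | starting material
19 | E alkenyldimethylalane from 7 (aluminium on C3, new methyl on C4) | C[Al](C)/C=C(\C)C/C=C/[C@@](C)(O[Si](CC)(CC)CC)CC/C=C(/C)I | intermediate (not isolated)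
20 | lithium alkenyltrimethylalanate from 19 | [Li+].C[Al-](C)(C)/C=C(\C)C/C=C/[C@@](C)(O[Si](CC)(CC)CC)CC/C=C(/C)I | intermediate (not isolated)
21 | lithium trimethylaluminate of the open-chain (1S,2S) C2 alkoxide (hydroxy ester stage) | [Li+].COc1ccc(COCC[C@@H](C(=C)C(=O)OC)[C@@H](O[Al-](C)(C)C)/C=C(\C)C/C=C/[C@@](C)(O[Si](CC)(CC)CC)CC/C=C(/C)I)cc1 | intermediate (not isolated)
22 | (4S,5S)-5-[(1E,4E,6S,9Z)-10-iodo-2,6-dimethyl-6-(triethylsilyloxy)undeca-1,4,9-trien-1-yl]-4-{2-[(4-methoxybenzyl)oxy]ethyl}-3-methylidenedihydrofuran-2(3H)-one | COc1ccc(COCC[C@H]2C(=C)C(=O)O[C@H]2/C=C(\C)C/C=C/[C@@](C)(O[Si](CC)(CC)CC)CC/C=C(/C)I)cc1 | intermediate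
23 | (4S,5S)-4-(2-hydroxyethyl)-5-[(1E,4E,6S,9Z)-10-iodo-2,6-dimethyl-6-(triethylsilyloxy)undeca-1,4,9-trien-1-yl]-3-methylidenedihydrofuran-2(3H)-one | OCC[C@H]1C(=C)C(=O)O[C@H]1/C=C(\C)C/C=C/[C@@](C)(O[Si](CC)(CC)CC)CC/C=C(/C)I | intermediate
24 | C13 aldehyde of the cis-lactone (1S,2S,8S; Z alkenyl iodide at C12) | O=CC[C@H]1C(=C)C(=O)O[C@H]1/C=C(\C)C/C=C/[C@@](C)(O[Si](CC)(CC)CC)CC/C=C(/C)I | intermediate
25 | (1S,2S,3E,6E,8S,11Z,13S)-13-hydroxy-8-(triethylsilyloxy)cembra-3,6,11,15(17)-tetraen-16,2-olide | C=C1C(=O)O[C@H]2/C=C(\C)C/C=C/[C@@](C)(O[Si](CC)(CC)CC)CC/C=C(/C)[C@@H](O)C[C@@H]12 | intermediate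
26 | (1S,2S,3E,6E,8S,11S,12R,13S)-11,12-epoxy-13-hydroxy-8-(triethylsilyloxy)cembra-3,6,15(17)-trien-16,2-olide | C=C1C(=O)O[C@H]2/C=C(\C)C/C=C/[C@@](C)(O[Si](CC)(CC)CC)CC[C@@H]3O[C@]3(C)[C@@H](O)C[C@@H]12 | intermediate
27 | (1S,2S,3E,6E,8S,11S,12S,13R)-13-acetoxy-11,12-epoxy-8-(triethylsilyloxy)cembra-3,6,15(17)-trien-16,2-olide | C=C1C(=O)O[C@H]2/C=C(\C)C/C=C/[C@@](C)(O[Si](CC)(CC)CC)CC[C@@H]3O[C@]3(C)[C@H](OC(C)=O)C[C@@H]12 | intermediate
28 | (1S,2S,3E,6E,8S,11S,12S,13R)-13-acetoxy-11,12-epoxy-8-hydroxycembra-3,6,15(17)-trien-16,2-olide (CNP0288879.2) | C=C1C(=O)O[C@H]2/C=C(\C)C/C=C/[C@@](C)(O)CC[C@@H]3O[C@]3(C)[C@H](OC(C)=O)C[C@@H]12 | target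

## Step count and least certain steps

Total step count: 18 (steps 1–5 to fragment 1, steps 6–11 to fragment 2, step 12 the union, steps 13–18 to the target).
Longest linear sequence: 13 steps (8 to 28 through steps 6–18).

**Step 12 (key step).** The most likely failure is incomplete facial selectivity in the addition to the aldehyde, because the two carbon substituents on C1 differ more in shape than in size and the acrylate carbon is not a strong σ-acceptor. Erosion of the C1 configuration by enolisation of 17 and competing methyl transfer are secondary risks, and the lactone may close slowly from the aluminate. The fallback sets out from 7 and 17 and comes back at 22. The same addition is run, and the C2-epimeric trans-lactone F1 that accompanies 22 is separated. It is opened with LiOH in aqueous THF at 0 °C to the γ-hydroxy acid F2 and closed again under Mitsunobu conditions (PPh3, DIAD), in which the carboxylate displaces the activated C2 oxygen with inversion. The C2 configuration is then corrected by an invertive C–O bond formation instead of being set in the C–C bond-forming event.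

**Step 15.** Two processes threaten the step: intermolecular coupling in competition with closure of the 14-membered ring, and low or wrong-sense facial selectivity at the aldehyde, since the nearest stereocentre (C1) is β to the carbonyl and the ring conformation cannot be predicted with confidence. The fallback sets out from the C13-epimer mixture obtained from 24 and comes back at 25. The mixture is oxidised with Dess–Martin periodinane to the enone F3, which is reduced under reagent control with the (R)-CBS oxazaborolidine and catecholborane at −78 °C; the alkenyl group acts as the large substituent, so the 13S alcohol 25 should result.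

**Step 10.** Carbonates from aliphatic aldehydes are less reactive and less well differentiated by the catalyst than aryl ones, so slow turnover, low enantioselectivity and double allylation of nitromethane are the likely problems. The fallback sets out from 10 and comes back at 15. A Henry reaction of 10 with 14 and dehydration (MsCl, Et3N) gives the nitroalkene F4. Conjugate addition of Meldrum's acid under a bifunctional cinchona-thiourea catalyst sets C1 and gives the adduct F5. Dimethylmethyleneammonium iodide in methanol at 65 °C (Mannich reaction, methanolysis, decarboxylation, loss of dimethylamine) then converts F5 into the methyl acrylate 15.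

**Step 11.** Once the aldehyde is formed, epimerisation at C1 or migration of the C15=C17 double bond into conjugation may occur, because C1–H is activated by both the formyl group and the acrylate; over-oxidation is a lesser risk. The fallback sets out from 15 and comes back at 17 without a new isolated compound. The oxygen-transfer chemistry is replaced by reductive cleavage of the nitro group: the nitronate 16 is added to aqueous TiCl3 buffered with NH4OAc (about pH 5), where reduction to the oxime and imine and hydrolysis give the aldehyde with no oxidant present.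

**Step 16.** Oxygen may be delivered to the wrong face if the ring conformation overrides allylic 1,3-strain, or if the interaction with the C12 methyl group dominates at vanadium and an erythro outcome results. The fallback sets out from 25 and comes back at 27. Oxidation gives the enone F3, and reduction with the (S)-CBS oxazaborolidine gives the 13R allylic alcohol F6. An erythro-selective directed epoxidation of F6 would give the epoxy alcohol F7, with the epoxide as in the target and C13 already R. Acetylation (Ac2O, pyridine, DMAP) returns to 27 and makes step 17 unnecessary.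

**Step 17.** Substitution may be sluggish or non-invertive at a ring carbinol next to a fully substituted epoxide carbon, through elimination toward C14 or participation of the epoxide oxygen; acetic acid is also a weak acid for this reaction. The fallback sets out from 26 and comes back at 27. Dess–Martin oxidation gives the epoxy ketone F8. Reduction with Zn(BH4)2 in ether at low temperature, where zinc chelates the ketone and epoxide oxygens and hydride should enter from the face away from C11 and its cis C10 substituent, gives the 13R epoxy alcohol F7. Acetylation returns to 27.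

## Further compounds

F1 | step 12 | (4S,5R) trans-lactone, the C2 epimer of 22 | COc1ccc(COCC[C@H]2C(=C)C(=O)O[C@@H]2/C=C(\C)C/C=C/[C@@](C)(O[Si](CC)(CC)CC)CC/C=C(/C)I)cc1
F2 | step 12 | (3S,4R,5E,8E,10S,13Z)-4-hydroxy-14-iodo-3-{2-[(4-methoxybenzyl)oxy]ethyl}-6,10-dimethyl-2-methylidene-10-(triethylsilyloxy)pentadeca-5,8,13-trienoic acid | COc1ccc(COCC[C@@H](C(=C)C(=O)O)[C@H](O)/C=C(\C)C/C=C/[C@@](C)(O[Si](CC)(CC)CC)CC/C=C(/C)I)cc1
F3 | step 15 | (1S,2S,3E,6E,8S,11Z)-13-oxo-8-(triethylsilyloxy)cembra-3,6,11,15(17)-tetraen-16,2-olide | C=C1C(=O)O[C@H]2/C=C(\C)C/C=C/[C@@](C)(O[Si](CC)(CC)CC)CC/C=C(/C)C(=O)C[C@@H]12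
F4 | step 10 | 1-methoxy-4-({[(3E)-4-nitrobut-3-en-1-yl]oxy}methyl)benzene | COc1ccc(COCC/C=C/[N+](=O)[O-])cc1
F5 | step 10 | 5-{(2S)-4-[(4-methoxybenzyl)oxy]-1-nitrobutan-2-yl}-2,2-dimethyl-1,3-dioxane-4,6-dione | COc1ccc(COCC[C@H](C[N+](=O)[O-])C2C(=O)OC(C)(C)OC2=O)cc1
F0 | step 11 | none | none
F6 | step 16 | (1S,2S,3E,6E,8S,11Z,13R)-13-hydroxy-8-(triethylsilyloxy)cembra-3,6,11,15(17)-tetraen-16,2-olide, the C13 epimer of 25 | C=C1C(=O)O[C@H]2/C=C(\C)C/C=C/[C@@](C)(O[Si](CC)(CC)CC)CC/C=C(/C)[C@H](O)C[C@@H]12
F7 | step 16 | (1S,2S,3E,6E,8S,11S,12R,13R)-11,12-epoxy-13-hydroxy-8-(triethylsilyloxy)cembra-3,6,15(17)-trien-16,2-olide, the C13 epimer of 26 | C=C1C(=O)O[C@H]2/C=C(\C)C/C=C/[C@@](C)(O[Si](CC)(CC)CC)CC[C@@H]3O[C@]3(C)[C@H](O)C[C@@H]12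
F8 | step 17 | (1S,2S,3E,6E,8S,11S,12S)-11,12-epoxy-13-oxo-8-(triethylsilyloxy)cembra-3,6,15(17)-trien-16,2-olide | C=C1C(=O)O[C@H]2/C=C(\C)C/C=C/[C@@](C)(O[Si](CC)(CC)CC)CC[C@@H]3O[C@]3(C)C(=O)C[C@@H]12
A1 | alternative 1 | open-chain cis-lactone with a prop-1-ynyl group on C2 and an allyl group on C8, epoxide and C13 acetate in place | C=C1C(=O)O[C@@H](C#CC)[C@H]1C[C@@H](OC(C)=O)[C@@]2(C)O[C@H]2CC[C@@](C)(CC=C)O[Si](CC)(CC)CC
A2 | alternative 1 | C8 triethylsilyl ether of the target (same constitution and configuration as 27) | C=C1C(=O)O[C@H]2/C=C(\C)C/C=C/[C@@](C)(O[Si](CC)(CC)CC)CC[C@@H]3O[C@]3(C)[C@H](OC(C)=O)C[C@@H]12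
A3 | alternative 2 | 14-membered carbocycle with ethynyl on C1 and free hydroxyl on C2, C13 4-methoxybenzyl ether and C8 triethylsilyl ether | O[C@H]1/C=C(\C)C/C=C/[C@@](C)(O[Si](CC)(CC)CC)CC/C=C(/C)[C@@H](OCc2ccc(OC)cc2)C[C@H]1C#C
A4 | alternative 2 | macrocyclic cis-fused methylene lactone with C13 4-methoxybenzyl ether and C8 triethylsilyl ether | C=C1C(=O)O[C@H]2/C=C(\C)C/C=C/[C@@](C)(O[Si](CC)(CC)CC)CC/C=C(/C)[C@@H](OCc3ccc(OC)cc3)C[C@@H]12
A5 | alternative 3 | open-chain saturated cis-lactone with a vinyl group on C8 and a Z alkenyl iodide at C11 | C1C(=O)O[C@@H](/C=C(\C)C/C=C/[C@@](C)(O[Si](CC)(CC)CC)C=C)[C@H]1C[C@H](OCc2ccc(OC)cc2)/C(C)=C\I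
A6 | alternative 3 | 14-membered triene with saturated cis-lactone, C13 4-methoxybenzyl ether and C8 triethylsilyl ether | C1C(=O)O[C@H]2/C=C(\C)C/C=C/[C@@](C)(O[Si](CC)(CC)CC)CC/C=C(/C)[C@@H](OCc3ccc(OC)cc3)C[C@@H]12
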